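# Proposed total synthesis of CNP0136963.1 (a resveratrol trimer, C42H32O9)

Locants used throughout:
- Ring A is the central benzene, carbons C-1a to C-6a.
- Ring B is the fused resorcinol ring, carbons C-1b to C-6b.
- C-7 is the bridge methine and C-8 the bridge methylene.
- Ring C is the seven-membered ring through C-7, C-8, C-1a, C-2a, C-3′, C-1b and C-2b.
- Ring D is the dihydrofuran O-1′, C-2′, C-3′, fused to ring A at C-2a and C-3a; C-3′ is shared with ring C.
- Ring E is the dihydrofuran O-1″, C-2″, C-3″, fused to ring A at C-5a and C-6a.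

## Analysis of the target

The core is a hexasubstituted benzene, ring A: C-1a carries C-8, C-2a and C-3a carry C-3′ and O-1′ of ring D, C-4a carries hydrogen, and C-5a and C-6a carry O-1″ and C-3″ of ring E. Ring C contains C-7, which bears a 4-hydroxyphenyl group, and ring B has hydroxyls at C-3b and C-5b. There are five stereocentres, C-7 (S), C-2′ and C-3′ (S,S) and C-2″ and C-3″ (R,R); both dihydrofurans are trans, and across ring C the C-7 aryl group and the C-3′–C-2′ bond lie on opposite faces. Ring E sits on the far edge of ring A, where no ring links it to the other three centres, so its absolute configuration cannot be relayed from them. The sensitive features are seven free phenols, two 4-oxybenzylic C–O bonds that ionise in acid and cleave on hydrogenolysis, and three doubly benzylic methines. The difficulties are the fully substituted ring A, the seven-membered ring between two arenes, and the isolated stereochemistry of ring E. The strategy rests on the pattern of oxygen at C-3a, hydrogen at C-4a and oxygen at C-5a with a carbon substituent at C-1a: this is the dioxygenated ring of a stilbene polyketide, so ring A can be folded from an open chain in which C-1a, C-3a and C-5a are ketone carbons and C-2a carries an ester carbon that later becomes C-3′.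

## Retrosynthetic reasoning

**Phenols.** Target 33 is traced to heptamethyl ether 32 by cutting seven O–CH3 bonds. Methyl ethers survive the organolithium, carbene and acid steps, and one Lewis-acid demethylation at the end avoids any hydrogenolysis near the benzylic C–O bonds of rings D and E.

**Ring E, ring bond.** 32 is the C-2″ epimer of 31, and 31 is cut at C-2″–C-3″ to hydrazone 29. This disconnection lets a chiral catalyst decide C-3″, which no neighbouring stereocentre can do. In 29 the future C-2″ is the methylene of a 4-methoxybenzyl ether on O-1″ and C-3″ is the hydrazone carbon on C-6a. Forward, oxidation gives diazo compound 30, a carbene inserts into the ether C–H bond, and acid epimerises C-2″ to trans.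

**Ring E, attachment to ring A.** 29 is cut at C-6a–C-3″ to aryllithium 27 (from bromide 25) and nitrile 26, by way of ketimine 28. Adding an aryl anion to a nitrile and exchanging the imine nitrogen avoids a condensation on a doubly ortho-substituted ketone. 25 comes from phenol 23 and chloride 24, and 23 from phenol 22 by bromination at C-6a. At that stage the only free phenol of the molecule is on ring A, which is what should make the bromination selective for ring A over ring B.

**Ring D.** 22 is cut at O-1′–C-2′ to carbinol 21, whose benzylic cation is trapped by the C-3a hydroxyl under equilibrating conditions, giving trans. 21 is cut at C-2′–aryl to aldehyde 19 and Grignard reagent 20. 19 goes back through epoxide 18 to ketone 17 by a one-carbon homologation. The gain is that C-3′ is created inside ring C, where the C-7 aryl group dictates its configuration.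

**Ring C.** 17 is cut at C-3′–C-1b to ester 15, through aryllithium 16. C-1b is meta to both methoxy groups of ring B, so an electrophilic acylation cannot form this bond. The bromine is therefore carried at C-1b from the first step, and the ring A ester serves as acyl donor.

**Ring A (key disconnection).** 15 is the protected form of resorcylate 14. 14 is cut at C-1a–C-2a, with the ester on C-2a traced to a ketene, which leads through triketo ester 13 and acylketene 12 to diketo-dioxinone 10 and methanol 11. The fold delivers the ester at C-2a, free hydroxyls at C-3a and C-5a, hydrogen at C-4a and C-6a and the bridge at C-1a in one operation, with no arene substitution.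

**Chain.** 10 is cut between the future C-1a and C-6a carbons to N-methoxy-N-methylamide 7 and keto-dioxinone 9, and 9 comes from dioxinone 8.

**C-7.** 7 is cut at C-7–aryl to acrylamide 5 and boronic acid 6. A catalytic enantioselective conjugate addition sets the one stereocentre from which the others on ring C follow. 5 comes from aldehyde 3 (through iminium salt 2) and phosphonate 4, and 3 from bromoarene 1.

## Alternatives that were turned down

Alternative 1: Ring C is disconnected at C-7–C-8, drawn as an alkene. The forward key step would be a ring-closing metathesis (second-generation Grubbs catalyst) between a vinyl group on C-1a and a 1-(4-methoxyphenyl)vinyl group on C-2b, giving the cyclic triaryl alkene A1. Hydrogenation would then create C-7.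
- For: metathesis is neutral and tolerant, so both dihydrofurans could be completed before ring C is closed. On this point it is stronger than the chosen route, which closes ring C with an organolithium on a crowded ester.
- Against: the metathesis substrate needs the complete hexasubstituted ring A, assembled by stepwise arene substitution with the regiochemical problems that chain folding avoids. The 1,1-disubstituted styrene lies between two ortho substituents and must give a trisubstituted alkene in a seven-membered ring, a slow case for ruthenium carbenes. C-7 would be the last centre made, by hydrogenating a hindered alkene whose faces differ only through the fold of the ring system, with both benzylic C–O bonds exposed to hydrogenolysis.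
- Comparison: the chosen route sets C-7 first, by catalyst control, and uses it to steer C-3′. It also needs no separate steps to functionalise ring A.

Alternative 2: Ring A is disconnected at C-1a–C-2a and C-5a–C-6a as an intramolecular Diels–Alder benzannulation. Forward, a silyl ketene acetal diene carried on a preformed trans-2,3-diaryl dihydrofuran would add to an aryl ynone tethered through C-7 and C-8. Loss of methanol would aromatise ring A to benzophenone A2 and close ring C in the same event.
- For: the aroyl group at C-6a and the free hydroxyl at C-5a arrive in place, and two rings form at once. Here it is stronger than the chosen route, which needs a late bromination whose selectivity must be earned.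
- Against: C-7, C-2′ and C-3′ must all be present before any ring links them, so their relationship has to be built in an open system. The diene is an acid- and moisture-sensitive ketene acetal next to an allylic, benzylic hydrogen at C-3′, and aromatisation of the dihydrofuran is an easy exit. The cycloaddition closes a seven-membered ring through a five-atom tether, which calls for prolonged heating. Ring E still has to be built.
- Comparison: the chosen route offers a precursor made in five steps, a ring closure run at room temperature once the ketene is trapped, and stereochemistry relayed through ring C.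

Alternative 3: Ring B is disconnected at both of its bonds to ring C (C-1b–C-3′ and C-2b–C-7). Forward, the enolate of a 2-indanone-1-carboxylate built on ring A would add to a dimethoxy-substituted aryne released by CsF. The aryl anion would close on the ketone and the strained alkoxide would fragment, expanding the five-membered ring to keto ester A3.
- For: two carbon–carbon bonds form in one operation, and the regiochemistry of addition to a 3-alkoxy aryne is the one required. It reaches ring C in fewer steps than the chosen route and is stronger in convergence.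
- Against: the only stereocentre of A3 is α to an ester and doubly benzylic, so it cannot hold its configuration. C-7 must then be made from the ketone by aryl addition and reductive removal of a tertiary benzylic alcohol, with no source of absolute control. The ring A oxygens arrive as methyl ethers that must be freed selectively beside four others.
- Comparison: the chosen route fixes C-7 in step 3 and delivers the ring A oxygens as free phenols that are distinct from every methyl ether.

Key step: step 6

## Remarks before the steps

Assumption on catalyst sense: (R,R)-2,5-diphenylbicyclo[2.2.2]octa-2,5-diene in step 3 is assumed to deliver the S methine, and Rh2(R-PTAD)4 in step 16 the R centre at C-3″. Should either give the antipode, the mirror-image ligand is used with no other change.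

Numbering convention: intermediates formed in the flask that differ in constitution from reactant and product are numbered; enolates, alkoxides and phenoxides of numbered compounds are not.

## Steps

Step 1
Reactants: 1 1-bromo-3,5-dimethoxybenzene
Product: 3 2-bromo-4,6-dimethoxybenzaldehyde, via aryl iminium salt 2 (not isolated)
Conditions: POCl3, DMF, 0 → 90 °C; then aq. NaOAc, rt
Reagents that add atoms: N,N-dimethylformamide, CN(C)C=O; phosphoryl chloride, O=P(Cl)(Cl)Cl; water, O
Why: Vilsmeier–Haack formylation; the chloroiminium ion made from POCl3 and DMF attacks the position para to one methoxy group and ortho to the other, next to bromine, rather than the more crowded site between the two methoxy groups, giving iminium chloride 2 (its chloride comes from POCl3), which water hydrolyses to the aldehyde. The minor regioisomer should be removable by crystallisation.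

Step 2
Reactants: 3 2-bromo-4,6-dimethoxybenzaldehyde; 4 diethyl {2-[methoxy(methyl)amino]-2-oxoethyl}phosphonate
Product: 5 (E)-3-(2-bromo-4,6-dimethoxyphenyl)-N-methoxy-N-methylprop-2-enamide
Conditions: NaH, THF, 0 °C → rt
Reagents that add atoms: none
Why: Horner–Wadsworth–Emmons olefination with a stabilised phosphonate anion; the reversible addition and the bulky di-ortho-substituted aryl group should both favour the E alkene.

Step 3
Reactants: 5 (E)-3-(2-bromo-4,6-dimethoxyphenyl)-N-methoxy-N-methylprop-2-enamide; 6 4-methoxyphenylboronic acid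
Product: 7 (3S)-3-(2-bromo-4,6-dimethoxyphenyl)-N-methoxy-3-(4-methoxyphenyl)-N-methylpropanamide
Conditions: [RhCl(C2H4)2]2 (2.5 mol %), (R,R)-2,5-diphenylbicyclo[2.2.2]octa-2,5-diene (5.5 mol %), 6 (2.5 equiv), aq. KOH (0.5 equiv), 1,4-dioxane–H2O 10:1, 50 °C
Reagents that add atoms: none
Why: Hayashi–Miyaura conjugate addition, an established reaction of β-aryl unsaturated N-methoxy-N-methylamides with rhodium–diene catalysts; the aryl–rhodium species held by the C2-symmetric diene inserts the alkene through one face to give the S methine, and water protonates the rhodium enolate. The aryl bromide should be inert to monovalent rhodium under these conditions.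

Step 4
Reactants: 8 2,2,6-trimethyl-4H-1,3-dioxin-4-one
Product: 9 2,2-dimethyl-6-(2-oxopropyl)-4H-1,3-dioxin-4-one
Conditions: 8 (2 equiv), LiN(SiMe3)2 (2 equiv), THF, −78 °C; then AcCl (1 equiv), −78 → −40 °C; aq. NH4Cl
Reagents that add atoms: acetyl chloride, CC(=O)Cl
Why: Vinylogous Claisen acylation; the lithium dienolate reacts with the acid chloride at its γ-carbon, and the second equivalent of dienolate takes up the more acidic proton of the product.

Step 5
Reactants: 9 2,2-dimethyl-6-(2-oxopropyl)-4H-1,3-dioxin-4-one; 7 (3S)-3-(2-bromo-4,6-dimethoxyphenyl)-N-methoxy-3-(4-methoxyphenyl)-N-methylpropanamide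
Product: 10 6-[(6S)-6-(2-bromo-4,6-dimethoxyphenyl)-6-(4-methoxyphenyl)-2,4-dioxohexyl]-2,2-dimethyl-4H-1,3-dioxin-4-one
Conditions: 9 (2 equiv), LiN(i-Pr)2 (4 equiv), THF, −78 °C; then 7 (1 equiv), −78 → −20 °C; aq. NH4Cl
Reagents that add atoms: none
Why: Claisen-type C-acylation of the dianion of 9 at its terminal carbon by the N-methoxy-N-methylamide, whose chelated tetrahedral intermediate prevents a second addition. The amide base is consumed in forming the dianion before 7 is added, so neither the bromoarene nor the methine of 7 should be metalated.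

Step 6
Reactants: 10 6-[(6S)-6-(2-bromo-4,6-dimethoxyphenyl)-6-(4-methoxyphenyl)-2,4-dioxohexyl]-2,2-dimethyl-4H-1,3-dioxin-4-one; 11 methanol
Product: 14 methyl 6-[(2S)-2-(2-bromo-4,6-dimethoxyphenyl)-2-(4-methoxyphenyl)ethyl]-2,4-dihydroxybenzoate, via acylketene 12 (not isolated), via triketo methyl ester 13 (not isolated)
Conditions: MeOH (10 equiv), PhMe, 110 °C (sealed tube); then Cs2CO3, MeOH, rt; then HCl, MeOH, rt
Reagents that add atoms: none
Why: On heating, the dioxinone of 10 fragments in a retro-[4+2] sense, expelling acetone and leaving acylketene 12, which methanol captures at the ketene carbon to give the open-chain 3,5,7-triketo ester 13. Cs2CO3 then enolises the most acidic methylene of 13, chain position 2 between the ester and the 3-oxo group, and this carbon adds to the 7-oxo group; acid completes the dehydration and the two remaining ketones enolise to the aromatic 2,4-dihydroxybenzoate. The closest known reaction type is the thermolysis of diketo-dioxinones with alcohol trapping followed by base-then-acid aldol aromatisation to 6-alkyl resorcylates, the laboratory counterpart of the orsellinate polyketide fold. Ring A closes in a six-membered exo-trig aldol mode (enolexo when the enolate is drawn through the ester carbonyl), forming the C-1a–C-2a bond. No stereocentre is formed, and the existing methine, which is β to the 7-oxo group of the chain and has no acidifying group of its own, should not epimerise under carbonate. The selectivity needed is aldol closure from chain position 2 onto position 7, over lactonisation to a pyranone and over Claisen closure onto the ester. It is secured by the methyl ester being a poor acyl acceptor beside three ketones and by closing the ring at room temperature under base, then acid, only after excess methanol has fully trapped the ketene. The ring B bromide and all methyl ethers are spectators.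

Step 7
Reactants: 14 methyl 6-[(2S)-2-(2-bromo-4,6-dimethoxyphenyl)-2-(4-methoxyphenyl)ethyl]-2,4-dihydroxybenzoate
Product: 15 methyl 6-[(2S)-2-(2-bromo-4,6-dimethoxyphenyl)-2-(4-methoxyphenyl)ethyl]-2,4-bis(methoxymethoxy)benzoate
Conditions: NaH (2.5 equiv), MOMCl (2.5 equiv), DMF, 0 °C → rt
Reagents that add atoms: chloromethyl methyl ether, COCCl
Why: Williamson-type acetal formation on both phenoxides; NaH overcomes the hydrogen bond of the C-3a hydroxyl to the ester. The two acetals are chosen because they fall together in step 12 under the acid that closes ring D.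

Step 8
Reactants: 15 methyl 6-[(2S)-2-(2-bromo-4,6-dimethoxyphenyl)-2-(4-methoxyphenyl)ethyl]-2,4-bis(methoxymethoxy)benzoate
Product: 17 (10S)-7,9-dimethoxy-10-(4-methoxyphenyl)-2,4-bis(methoxymethoxy)-10,11-dihydro-5H-dibenzo[a,d][7]annulen-5-one, via aryllithium 16 (not isolated)
Conditions: t-BuLi (2.1 equiv), THF, −78 °C, then −78 → −20 °C; aq. NH4Cl
Reagents that add atoms: none
Why: Parham cyclisation; bromine–lithium exchange at C-1b is much faster than attack of t-BuLi on the di-ortho-substituted ester or any deprotonation, and aryllithium 16 then adds to the ester across a seven-membered transition state held in place by the two arenes. The hindered diaryl ketone formed on collapse (annulene C-5 is the future C-3′ and annulene C-10 is C-7) should resist a second addition.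

Step 9
Reactants: 17 (10S)-7,9-dimethoxy-10-(4-methoxyphenyl)-2,4-bis(methoxymethoxy)-10,11-dihydro-5H-dibenzo[a,d][7]annulen-5-one
Product: 18 (10S)-7,9-dimethoxy-10-(4-methoxyphenyl)-2,4-bis(methoxymethoxy)-10,11-dihydrospiro[dibenzo[a,d][7]annulene-5,2′-oxirane] (either configuration at the spiro carbon)
Conditions: Me3S+ I− (3 equiv), n-BuLi (2.9 equiv), THF, 0 °C → rt
Reagents that add atoms: trimethylsulfonium iodide, C[S+](C)C.[I-]
Why: Corey–Chaykovsky epoxidation; the small sulfonium methylide adds to the non-enolisable, hindered diaryl ketone and the betaine closes to the spiro-epoxide. Its configuration is irrelevant because the spiro carbon is ionised in step 10.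

Step 10
Reactants: 18 (10S)-7,9-dimethoxy-10-(4-methoxyphenyl)-2,4-bis(methoxymethoxy)-10,11-dihydrospiro[dibenzo[a,d][7]annulene-5,2′-oxirane]
Product: 19 (5S,10S)-7,9-dimethoxy-10-(4-methoxyphenyl)-2,4-bis(methoxymethoxy)-10,11-dihydro-5H-dibenzo[a,d][7]annulene-5-carbaldehyde
Conditions: ZnI2 (0.5 equiv), PhMe, rt
Reagents that add atoms: none
Why: Meinwald rearrangement; ZnI2 opens the epoxide at the doubly benzylic carbon, which the oxygens at C-3a and C-5a stabilise, and a 1,2-hydride shift gives the aldehyde. The methoxy group at C-3b forces the C-7 aryl group pseudo-axial, a substituent on the same face at the neighbouring benzylic carbon would collide with it, and so the formyl group should take the opposite face (5S), a preference the enolisable aldehyde can also reach by equilibration.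

Step 11
Reactants: 19 (5S,10S)-7,9-dimethoxy-10-(4-methoxyphenyl)-2,4-bis(methoxymethoxy)-10,11-dihydro-5H-dibenzo[a,d][7]annulene-5-carbaldehyde; 20 (4-methoxyphenyl)magnesium bromide
Product: 21 [(5S,10S)-7,9-dimethoxy-10-(4-methoxyphenyl)-2,4-bis(methoxymethoxy)-10,11-dihydro-5H-dibenzo[a,d][7]annulen-5-yl](4-methoxyphenyl)methanol (both carbinol epimers)
Conditions: 20 (3 equiv), THF, −78 → 0 °C; aq. NH4Cl
Reagents that add atoms: none
Why: Grignard addition to the aldehyde at low temperature to limit enolisation; the new carbinol centre is left as a mixture because it is ionised in step 12.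

Step 12
Reactants: 21 [(5S,10S)-7,9-dimethoxy-10-(4-methoxyphenyl)-2,4-bis(methoxymethoxy)-10,11-dihydro-5H-dibenzo[a,d][7]annulen-5-yl](4-methoxyphenyl)methanol
Product: 22 (7S,2′S,3′S)-tetracyclic 5a-phenol (rings A to D closed; ring D trans; hydrogen at C-6a)
Conditions: HCl (1 M in MeOH–THF 1:1), 45 °C
Reagents that add atoms: none
Why: Acid removes both methoxymethyl acetals and ionises the 4-methoxybenzylic alcohol to a quinone-methide-like cation, which the C-3a hydroxyl traps in a five-membered closure (the known acid-mediated dihydrobenzofuran formation). The closure is reversible, so the C-2′ aryl group should settle trans to ring B at C-3′, giving (2′S,3′S).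

Step 13
Reactants: 22 (7S,2′S,3′S)-tetracyclic 5a-phenol
Product: 23 (7S,2′S,3′S)-6a-bromo tetracyclic 5a-phenol
Conditions: NBS (1.0 equiv), i-Pr2NH (10 mol %), CH2Cl2, −78 → 0 °C
Reagents that add atoms: N-bromosuccinimide, O=C1CCC(=O)N1Br
Why: Amine-catalysed ortho-bromination of a phenol; the N-bromoamine delivers bromine through a hydrogen bond to the only free hydroxyl, so ring A should react before the methyl-ether rings. Of its two ortho sites C-6a is also para to O-1′, the usual position of substitution in 5-alkylresorcinol derivatives.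

Step 14
Reactants: 23 (7S,2′S,3′S)-6a-bromo tetracyclic 5a-phenol; 24 4-methoxybenzyl chloride
Product: 25 (7S,2′S,3′S)-6a-bromo tetracyclic 5a-(4-methoxybenzyl) ether
Conditions: 24 (1.3 equiv), K2CO3 (2 equiv), n-Bu4NI (10 mol %), DMF, 50 °C
Reagents that add atoms: none
Why: Williamson etherification; the benzyl group is a building block, its methylene becoming C-2″ and its arene the 4-methoxyphenyl group of ring E.

Step 15
Reactants: 25 (7S,2′S,3′S)-6a-bromo tetracyclic 5a-(4-methoxybenzyl) ether; 26 3,5-dimethoxybenzonitrile
Product: 29 6a-[(3,5-dimethoxyphenyl)(hydrazinylidene)methyl] tetracyclic 5a-(4-methoxybenzyl) ether, via ring A aryllithium 27 (not isolated), via N–H ketimine 28 (not isolated)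
Conditions: t-BuLi (2.1 equiv), THF, −78 °C; 26 (1.5 equiv), −78 → 0 °C; MeOH; then N2H4·H2O (10 equiv), AcOH, EtOH, 60 °C
Reagents that add atoms: hydrazine, NN
Why: Bromine–lithium exchange gives aryllithium 27, which adds once to the nitrile because the N-lithio ketimine cannot accept a second nucleophile. The N–H ketimine 28 then exchanges its nitrogen with hydrazine (transimination), which should be far easier than condensing hydrazine with the corresponding doubly ortho-substituted ketone.

Step 16
Reactants: 29 6a-[(3,5-dimethoxyphenyl)(hydrazinylidene)methyl] tetracyclic 5a-(4-methoxybenzyl) ether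
Product: 31 (7S,2′S,3′S,2″S,3″R)-heptamethyl ether with cis ring E, via diaryldiazomethane 30 (not isolated)
Conditions: MnO2 (10 equiv), CH2Cl2, 0 °C, filtration; then Rh2(R-PTAD)4 [dirhodium tetrakis((R)-N-phthaloyl-1-adamantylglycinate)] (1 mol %), CH2Cl2, 0 °C
Reagents that add atoms: none
Why: MnO2 dehydrogenates the hydrazone to diazo compound 30, and the chiral dirhodium tetracarboxylate turns it into a donor/donor carbene that inserts into the 1,5-related C–H bond next to oxygen of the 4-methoxybenzyl ether, the known route from 2-benzyloxybenzophenone hydrazones to 2,3-diaryl-2,3-dihydrobenzofurans. The catalyst, not the distant stereocentres, should set C-3″ as R, and the insertion is expected to give the 2,3-cis isomer.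

Step 17
Reactants: 31 (7S,2′S,3′S,2″S,3″R)-heptamethyl ether with cis ring E
Product: 32 (7S,2′S,3′S,2″R,3″R)-heptamethyl ether of the target
Conditions: CF3CO2H (5 equiv), CH2Cl2, 0 °C → rt
Reagents that add atoms: none
Why: Acid-mediated epimerisation; the benzylic C-2″–O bond opens reversibly to the 4-methoxybenzylic cation and recloses under thermodynamic control to the trans ring. C-3″ is outside the ionising system and keeps its configuration, the already trans ring D returns unchanged, and the low temperature is meant to keep the cation from being captured by a neighbouring arene.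

Step 18
Reactants: 32 (7S,2′S,3′S,2″R,3″R)-heptamethyl ether of the target
Product: 33 CNP0136963.1
Conditions: BBr3 (14 equiv), CH2Cl2, −78 °C → rt; then MeOH, H2O
Reagents that add atoms: none
Why: Lewis-acid cleavage of the seven aryl methyl ethers; any opening of the dihydrofurans to benzylic bromides at the borate stage should be reversed on aqueous work-up, where the phenols reclose to the more stable trans rings.

## Compound list

1 | 1-bromo-3,5-dimethoxybenzene | COc1cc(Br)cc(OC)c1 | starting material
2 | N-[(2-bromo-4,6-dimethoxyphenyl)methylidene]-N-methylmethanaminium chloride (aryl iminium salt, formed in the flask) | COc1cc(Br)c(C=[N+](C)C)c(OC)c1.[Cl-] | intermediate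
3 | 2-bromo-4,6-dimethoxybenzaldehyde | COc1cc(Br)c(C=O)c(OC)c1 | intermediate
4 | diethyl {2-[methoxy(methyl)amino]-2-oxoethyl}phosphonate | CCOP(=O)(CC(=O)N(C)OC)OCC | starting material
5 | (E)-3-(2-bromo-4,6-dimethoxyphenyl)-N-methoxy-N-methylprop-2-enamide | COc1cc(Br)c(/C=C/C(=O)N(C)OC)c(OC)c1 | intermediate
6 | 4-methoxyphenylboronic acid | COc1ccc(B(O)O)cc1 | starting material
7 | (3S)-3-(2-bromo-4,6-dimethoxyphenyl)-N-methoxy-3-(4-methoxyphenyl)-N-methylpropanamide | COc1ccc([C@@H](c2c(Br)cc(OC)cc2OC)CC(=O)N(C)OC)cc1 | intermediate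
8 | 2,2,6-trimethyl-4H-1,3-dioxin-4-one | CC1=CC(=O)OC(C)(C)O1 | starting material
9 | 2,2-dimethyl-6-(2-oxopropyl)-4H-1,3-dioxin-4-one | CC(=O)CC1=CC(=O)OC(C)(C)O1 | intermediate
10 | 6-[(6S)-6-(2-bromo-4,6-dimethoxyphenyl)-6-(4-methoxyphenyl)-2,4-dioxohexyl]-2,2-dimethyl-4H-1,3-dioxin-4-one | COc1ccc([C@@H](c2c(Br)cc(OC)cc2OC)CC(=O)CC(=O)CC2=CC(=O)OC(C)(C)O2)cc1 | intermediate
11 | methanol | CO | starting material
12 | (9S)-9-(2-bromo-4,6-dimethoxyphenyl)-9-(4-methoxyphenyl)nona-1-ene-1,3,5,7-tetrone (acylketene, formed in the flask) | COc1ccc([C@@H](c2c(Br)cc(OC)cc2OC)CC(=O)CC(=O)CC(=O)C=C=O)cc1 | intermediate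
13 | methyl (9S)-9-(2-bromo-4,6-dimethoxyphenyl)-9-(4-methoxyphenyl)-3,5,7-trioxononanoate (formed in the flask) | COc1ccc([C@@H](c2c(Br)cc(OC)cc2OC)CC(=O)CC(=O)CC(=O)CC(=O)OC)cc1 | intermediate
14 | methyl 6-[(2S)-2-(2-bromo-4,6-dimethoxyphenyl)-2-(4-methoxyphenyl)ethyl]-2,4-dihydroxybenzoate | COc1ccc([C@@H](c2c(Br)cc(OC)cc2OC)Cc2cc(O)cc(O)c2C(=O)OC)cc1 | intermediate
15 | methyl 6-[(2S)-2-(2-bromo-4,6-dimethoxyphenyl)-2-(4-methoxyphenyl)ethyl]-2,4-bis(methoxymethoxy)benzoate | COc1ccc([C@@H](c2c(Br)cc(OC)cc2OC)Cc2cc(OCOC)cc(OCOC)c2C(=O)OC)cc1 | intermediate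
16 | methyl 6-[(2S)-2-(2-lithio-4,6-dimethoxyphenyl)-2-(4-methoxyphenyl)ethyl]-2,4-bis(methoxymethoxy)benzoate (formed in the flask) | COc1ccc([C@@H](c2c([Li])cc(OC)cc2OC)Cc2cc(OCOC)cc(OCOC)c2C(=O)OC)cc1 | intermediate
17 | (10S)-7,9-dimethoxy-10-(4-methoxyphenyl)-2,4-bis(methoxymethoxy)-10,11-dihydro-5H-dibenzo[a,d][7]annulen-5-one | COc1ccc([C@@H]2Cc3cc(OCOC)cc(OCOC)c3C(=O)c3cc(OC)cc(OC)c32)cc1 | intermediate
18 | (10S)-7,9-dimethoxy-10-(4-methoxyphenyl)-2,4-bis(methoxymethoxy)-10,11-dihydrospiro[dibenzo[a,d][7]annulene-5,2′-oxirane], spiro carbon undefined | COc1ccc([C@@H]2Cc3cc(OCOC)cc(OCOC)c3C4(CO4)c3cc(OC)cc(OC)c32)cc1 | intermediate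
19 | (5S,10S)-7,9-dimethoxy-10-(4-methoxyphenyl)-2,4-bis(methoxymethoxy)-10,11-dihydro-5H-dibenzo[a,d][7]annulene-5-carbaldehyde | COc1ccc([C@@H]2Cc3cc(OCOC)cc(OCOC)c3[C@@H](C=O)c3cc(OC)cc(OC)c32)cc1 | intermediate
20 | (4-methoxyphenyl)magnesium bromide | COc1ccc([Mg]Br)cc1 | starting material
21 | [(5S,10S)-7,9-dimethoxy-10-(4-methoxyphenyl)-2,4-bis(methoxymethoxy)-10,11-dihydro-5H-dibenzo[a,d][7]annulen-5-yl](4-methoxyphenyl)methanol, carbinol carbon undefined | COc1ccc([C@@H]2Cc3cc(OCOC)cc(OCOC)c3[C@@H](C(O)c3ccc(OC)cc3)c3cc(OC)cc(OC)c32)cc1 | intermediate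
22 | (7S,2′S,3′S)-tetracyclic 5a-phenol: rings A to D closed, ring D trans, hydroxyl at C-5a, hydrogen at C-4a and C-6a, methoxy at C-3b and C-5b, 4-methoxyphenyl at C-7 and C-2′ | COc1ccc([C@@H]2Cc3c4c(cc(O)c3)O[C@H](c3ccc(OC)cc3)[C@H]4c3cc(OC)cc(OC)c32)cc1 | intermediate
23 | (7S,2′S,3′S)-6a-bromo tetracyclic 5a-phenol: the tetracyclic phenol carrying bromine at C-6a | COc1ccc([C@@H]2Cc3c4c(cc(O)c3Br)O[C@H](c3ccc(OC)cc3)[C@H]4c3cc(OC)cc(OC)c32)cc1 | intermediate
24 | 4-methoxybenzyl chloride | COc1ccc(CCl)cc1 | starting material
25 | (7S,2′S,3′S)-6a-bromo tetracyclic 5a-(4-methoxybenzyl) ether | COc1ccc([C@@H]2Cc3c4c(cc(OCc5ccc(OC)cc5)c3Br)O[C@H](c3ccc(OC)cc3)[C@H]4c3cc(OC)cc(OC)c32)cc1 | intermediate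
26 | 3,5-dimethoxybenzonitrile | COc1cc(OC)cc(C#N)c1 | starting material
27 | ring A aryllithium: 6a-lithio tetracyclic 5a-(4-methoxybenzyl) ether (formed in the flask) | COc1ccc([C@@H]2Cc3c4c(cc(OCc5ccc(OC)cc5)c3[Li])O[C@H](c3ccc(OC)cc3)[C@H]4c3cc(OC)cc(OC)c32)cc1 | intermediate
28 | N–H ketimine: 6a-[(3,5-dimethoxyphenyl)(imino)methyl] tetracyclic 5a-(4-methoxybenzyl) ether (formed in the flask) | COc1ccc([C@@H]2Cc3c4c(cc(OCc5ccc(OC)cc5)c3C(=N)c3cc(OC)cc(OC)c3)O[C@H](c3ccc(OC)cc3)[C@H]4c3cc(OC)cc(OC)c32)cc1 | intermediate
29 | 6a-[(3,5-dimethoxyphenyl)(hydrazinylidene)methyl] tetracyclic 5a-(4-methoxybenzyl) ether (hydrazone) | COc1ccc([C@@H]2Cc3c4c(cc(OCc5ccc(OC)cc5)c3C(=NN)c3cc(OC)cc(OC)c3)O[C@H](c3ccc(OC)cc3)[C@H]4c3cc(OC)cc(OC)c32)cc1 | intermediate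
30 | diaryldiazomethane: 6a-[diazo(3,5-dimethoxyphenyl)methyl] tetracyclic 5a-(4-methoxybenzyl) ether (formed in the flask) | COc1ccc([C@@H]2Cc3c4c(cc(OCc5ccc(OC)cc5)c3C(=[N+]=[N-])c3cc(OC)cc(OC)c3)O[C@H](c3ccc(OC)cc3)[C@H]4c3cc(OC)cc(OC)c32)cc1 | intermediate
31 | (7S,2′S,3′S,2″S,3″R)-heptamethyl ether with cis ring E | COc1ccc([C@@H]2Cc3c4c(cc5c3[C@@H](c3cc(OC)cc(OC)c3)[C@@H](c3ccc(OC)cc3)O5)O[C@H](c3ccc(OC)cc3)[C@H]4c3cc(OC)cc(OC)c32)cc1 | intermediate
32 | (7S,2′S,3′S,2″R,3″R)-heptamethyl ether of the target, trans ring E | COc1ccc([C@@H]2Cc3c4c(cc5c3[C@@H](c3cc(OC)cc(OC)c3)[C@H](c3ccc(OC)cc3)O5)O[C@H](c3ccc(OC)cc3)[C@H]4c3cc(OC)cc(OC)c32)cc1 | intermediate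
33 | CNP0136963.1, (7S,2′S,3′S,2″R,3″R) | Oc1ccc([C@@H]2Cc3c4c(cc5c3[C@@H](c3cc(O)cc(O)c3)[C@H](c3ccc(O)cc3)O5)O[C@H](c3ccc(O)cc3)[C@H]4c3cc(O)cc(O)c32)cc1 | target

## Step count and least certain steps

Total: 18 steps. Longest linear sequence: 17 steps (steps 1–3 and 5–18, from 1); step 4 is a one-step side branch.

**Step 6 (key step).** The acylketene may be captured by an enol oxygen of its own chain, or the triketo ester may close through oxygen to a pyranone instead of through carbon, because several nucleophilic and electrophilic sites compete in one flexible chain. Fallback, from 10 back to 14: 10 is stirred with Et3N in CH2Cl2 at room temperature, which should bring about the corresponding aldol closure (dioxinone C-5 onto the distal ketone) and dehydration while the dioxinone is still intact. This gives 7-hydroxy-2,2-dimethyl-5-[(2S)-2-(2-bromo-4,6-dimethoxyphenyl)-2-(4-methoxyphenyl)ethyl]-4H-1,3-benzodioxin-4-one F1. NaOMe in MeOH then opens the cyclic acetal ester of F1 to 14, so no free ketene or open triketo ester is involved.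

**Step 3.** Insertion of the twisted, doubly ortho-substituted β-aryl alkene into the aryl–rhodium bond may be slow, so that protodeboronation of 6 wins, and the twist may erode face discrimination. Fallback, from 5 back to 7, using a stoichiometric auxiliary and an organocopper reagent: 5 is hydrolysed (KOH, aq. EtOH, 80 °C) to (E)-3-(2-bromo-4,6-dimethoxyphenyl)prop-2-enoic acid F2. Pivaloyl chloride and Et3N in THF convert F2 in the flask to the mixed pivalic anhydride F3, and LiCl with (R)-4-phenyl-1,3-oxazolidin-2-one then gives the N-enoyl oxazolidinone F4. Grignard reagent 20 with CuBr·SMe2 in THF at −40 °C adds to the chelated s-cis enoyl imide from the face away from the phenyl group, which should give the (3S) adduct F5. Me(MeO)NH·HCl and AlMe3 in CH2Cl2 exchange the auxiliary of F5 for the N-methoxy-N-methylamide, returning 7.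

**Step 8.** The aryllithium may be protonated before it finds the crowded ester, or may exchange with the acidic hydrogen at C-4a between the two acetal oxygens, leaving the ring open. Fallback, from 15 back to 17, replacing the crowded ester by a slim, linear nitrile as the acceptor: LiAlH4 (THF, 0 °C) should reduce 15 to the benzylic alcohol F6, which Dess–Martin periodinane oxidises to the benzaldehyde F7. NH2OH·HCl and pyridine in EtOH give the aldoxime F8, and (CF3CO)2O with Et3N in CH2Cl2 dehydrates it to the benzonitrile F9. t-BuLi in THF at −78 °C gives the ring B aryllithium F10, which should add to the nitrile carbon, where the ortho substituents do not block the out-of-plane approach, to give after a methanol quench the cyclic N–H ketimine F11. Aqueous oxalic acid in THF at room temperature hydrolyses F11 to 17 without touching the acetals.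

**Step 13.** Bromination may spread to C-4a or to ring B, or run on to a dibromide, because several positions of similar electron density are present. Fallback, from 22 back to 29, using a reaction that only a free phenol can undergo: MgCl2, Et3N and paraformaldehyde in MeCN at reflux formylate ortho to the magnesium phenoxide, giving the 6a-formyl phenol F12. Chloride 24 with K2CO3 gives the 4-methoxybenzyl ether F13, and 3,5-dimethoxyphenylmagnesium bromide adds to it to give the diaryl carbinol F14. Dess–Martin periodinane oxidises F14 to the 6a-(3,5-dimethoxybenzoyl) ketone F15. N2H4·H2O and AcOH in n-BuOH at 110 °C convert F15 to 29.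

**Step 16.** The hindered carbene may dimerise to an azine or insert with poor enantio- or diastereocontrol, and the sense of induction is assumed, not derived. Fallback, from 28 back to 32, accepting a separation in place of catalyst control (it also bypasses the epimerisation of step 17): 28 is hydrolysed with aqueous oxalic acid in place of the hydrazine treatment, giving the 6a-(3,5-dimethoxybenzoyl) ketone F15. Me3S+ I− and n-BuLi give the epoxide F16, and ZnI2 rearranges it to the diarylacetaldehyde F17. Grignard reagent 20 gives the carbinol F18. CF3CO2H with pentamethylbenzene in CH2Cl2 removes the 4-methoxybenzyl group of F18 and closes ring E trans in both absolute senses, giving 32 together with its (2″S,3″S) diastereomer F19. The two are diastereomers and would be separated by chromatography.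

## Further compounds

F1 | step 6 | 7-hydroxy-2,2-dimethyl-5-[(2S)-2-(2-bromo-4,6-dimethoxyphenyl)-2-(4-methoxyphenyl)ethyl]-4H-1,3-benzodioxin-4-one | COc1ccc([C@@H](c2c(Br)cc(OC)cc2OC)Cc2cc(O)cc3c2C(=O)OC(C)(C)O3)cc1
F2 | step 3 | (E)-3-(2-bromo-4,6-dimethoxyphenyl)prop-2-enoic acid | COc1cc(Br)c(/C=C/C(=O)O)c(OC)c1
F3 | step 3 | (E)-3-(2-bromo-4,6-dimethoxyphenyl)prop-2-enoic pivalic anhydride | COc1cc(Br)c(/C=C/C(=O)OC(=O)C(C)(C)C)c(OC)c1
F4 | step 3 | (4R)-3-[(E)-3-(2-bromo-4,6-dimethoxyphenyl)prop-2-enoyl]-4-phenyl-1,3-oxazolidin-2-one | COc1cc(Br)c(/C=C/C(=O)N2C(=O)OC[C@H]2c2ccccc2)c(OC)c1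
F5 | step 3 | (4R)-3-[(3S)-3-(2-bromo-4,6-dimethoxyphenyl)-3-(4-methoxyphenyl)propanoyl]-4-phenyl-1,3-oxazolidin-2-one | COc1ccc([C@@H](c2c(Br)cc(OC)cc2OC)CC(=O)N2C(=O)OC[C@H]2c2ccccc2)cc1
F6 | step 8 | {2-[(2S)-2-(2-bromo-4,6-dimethoxyphenyl)-2-(4-methoxyphenyl)ethyl]-4,6-bis(methoxymethoxy)phenyl}methanol | COc1ccc([C@@H](c2c(Br)cc(OC)cc2OC)Cc2cc(OCOC)cc(OCOC)c2CO)cc1
F7 | step 8 | 2-[(2S)-2-(2-bromo-4,6-dimethoxyphenyl)-2-(4-methoxyphenyl)ethyl]-4,6-bis(methoxymethoxy)benzaldehyde | COc1ccc([C@@H](c2c(Br)cc(OC)cc2OC)Cc2cc(OCOC)cc(OCOC)c2C=O)cc1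
F8 | step 8 | 2-[(2S)-2-(2-bromo-4,6-dimethoxyphenyl)-2-(4-methoxyphenyl)ethyl]-4,6-bis(methoxymethoxy)benzaldehyde oxime, oxime geometry undefined | COc1ccc([C@@H](c2c(Br)cc(OC)cc2OC)Cc2cc(OCOC)cc(OCOC)c2C=NO)cc1
F9 | step 8 | 2-[(2S)-2-(2-bromo-4,6-dimethoxyphenyl)-2-(4-methoxyphenyl)ethyl]-4,6-bis(methoxymethoxy)benzonitrile | COc1ccc([C@@H](c2c(Br)cc(OC)cc2OC)Cc2cc(OCOC)cc(OCOC)c2C#N)cc1
F10 | step 8 | 2-[(2S)-2-(2-lithio-4,6-dimethoxyphenyl)-2-(4-methoxyphenyl)ethyl]-4,6-bis(methoxymethoxy)benzonitrile | COc1ccc([C@@H](c2c([Li])cc(OC)cc2OC)Cc2cc(OCOC)cc(OCOC)c2C#N)cc1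
F11 | step 8 | (10S)-7,9-dimethoxy-10-(4-methoxyphenyl)-2,4-bis(methoxymethoxy)-10,11-dihydro-5H-dibenzo[a,d][7]annulen-5-imine | COc1ccc([C@@H]2Cc3cc(OCOC)cc(OCOC)c3C(=N)c3cc(OC)cc(OC)c32)cc1
F12 | step 13 | 6a-formyl tetracyclic 5a-phenol | COc1ccc([C@@H]2Cc3c4c(cc(O)c3C=O)O[C@H](c3ccc(OC)cc3)[C@H]4c3cc(OC)cc(OC)c32)cc1
F13 | step 13 | 6a-formyl tetracyclic 5a-(4-methoxybenzyl) ether | COc1ccc([C@@H]2Cc3c4c(cc(OCc5ccc(OC)cc5)c3C=O)O[C@H](c3ccc(OC)cc3)[C@H]4c3cc(OC)cc(OC)c32)cc1
F14 | step 13 | 6a-[(3,5-dimethoxyphenyl)(hydroxy)methyl] tetracyclic 5a-(4-methoxybenzyl) ether, carbinol carbon undefined | COc1ccc([C@@H]2Cc3c4c(cc(OCc5ccc(OC)cc5)c3C(O)c3cc(OC)cc(OC)c3)O[C@H](c3ccc(OC)cc3)[C@H]4c3cc(OC)cc(OC)c32)cc1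
F15 | step 13 | 6a-(3,5-dimethoxybenzoyl) tetracyclic 5a-(4-methoxybenzyl) ether | COc1ccc([C@@H]2Cc3c4c(cc(OCc5ccc(OC)cc5)c3C(=O)c3cc(OC)cc(OC)c3)O[C@H](c3ccc(OC)cc3)[C@H]4c3cc(OC)cc(OC)c32)cc1
F16 | step 16 | 6a-[2-(3,5-dimethoxyphenyl)oxiran-2-yl] tetracyclic 5a-(4-methoxybenzyl) ether, oxirane carbon undefined | COc1ccc([C@@H]2Cc3c4c(cc(OCc5ccc(OC)cc5)c3C5(CO5)c3cc(OC)cc(OC)c3)O[C@H](c3ccc(OC)cc3)[C@H]4c3cc(OC)cc(OC)c32)cc1
F17 | step 16 | 6a-[1-(3,5-dimethoxyphenyl)-2-oxoethyl] tetracyclic 5a-(4-methoxybenzyl) ether, methine undefined | COc1ccc([C@@H]2Cc3c4c(cc(OCc5ccc(OC)cc5)c3C(C=O)c3cc(OC)cc(OC)c3)O[C@H](c3ccc(OC)cc3)[C@H]4c3cc(OC)cc(OC)c32)cc1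
F18 | step 16 | 6a-[1-(3,5-dimethoxyphenyl)-2-hydroxy-2-(4-methoxyphenyl)ethyl] tetracyclic 5a-(4-methoxybenzyl) ether, both new centres undefined | COc1ccc([C@@H]2Cc3c4c(cc(OCc5ccc(OC)cc5)c3C(C(O)c3ccc(OC)cc3)c3cc(OC)cc(OC)c3)O[C@H](c3ccc(OC)cc3)[C@H]4c3cc(OC)cc(OC)c32)cc1
F19 | step 16 | (7S,2′S,3′S,2″S,3″S)-heptamethyl ether, the trans ring E diastereomer | COc1ccc([C@@H]2Cc3c4c(cc5c3[C@H](c3cc(OC)cc(OC)c3)[C@@H](c3ccc(OC)cc3)O5)O[C@H](c3ccc(OC)cc3)[C@H]4c3cc(OC)cc(OC)c32)cc1
A1 | alternative 1 | ring C triaryl alkene (heptamethyl ether with a double bond between C-7 and C-8) | COc1ccc(C2=Cc3c4c(cc5c3[C@@H](c3cc(OC)cc(OC)c3)[C@H](c3ccc(OC)cc3)O5)O[C@H](c3ccc(OC)cc3)[C@H]4c3cc(OC)cc(OC)c32)cc1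
A2 | alternative 2 | tetracyclic ortho-hydroxy benzophenone (hydroxyl at C-5a, 3,5-dimethoxybenzoyl at C-6a, rings A to D in place) | COc1ccc([C@@H]2Cc3c4c(cc(O)c3C(=O)c3cc(OC)cc(OC)c3)O[C@H](c3ccc(OC)cc3)[C@H]4c3cc(OC)cc(OC)c32)cc1
A3 | alternative 3 | methyl 2,4,7,9-tetramethoxy-10-oxo-10,11-dihydro-5H-dibenzo[a,d][7]annulene-5-carboxylate, one enantiomer at C-5 | COC(=O)[C@H]1c2cc(OC)cc(OC)c2C(=O)Cc2cc(OC)cc(OC)c21
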